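**Plan**

- Retrosynthetic cuts, in order: (a) the pendant lactone at pyrrole Cα–CH(O) and at CH2–Cα(lactone), leaving a formyl group; (b) the bond between the pyrrole β-carbon and the β-carbon of the ring-fused γ-lactone, which opens the cyclohexane and uncovers an α-methylbutenolide; (c) the butenolide at Cγ–CH2; (d) the two pyrrole N–C bonds; (e) the CH(Et)–CH(azepine) bond.
- Enabling feature: the β-carbon of the fused γ-lactone is bonded to the pyrrole β-carbon, and its γ-carbon (O–CH) lies in the same six-membered ring, three atoms from pyrrole C-2. The pyrrole–CH bond is therefore the conjugate-addition bond of a butenolide tethered through its γ-carbon.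
- Forward order: acyclic chain by an organocatalytic nitro-Michael addition; azepine and pyrrole together by a tethered Paal–Knorr condensation; butenolide; cyclohexane and fused lactone in the key step; pendant lactone last.
- Stereochemistry: the two adjacent CH centres come from the (S)-diphenylprolinol silyl ether catalyst (syn adduct). Both O–CH centres come from ligand-controlled chromium allylations. The ring-fusion and α-methyl centres come from the tether and convex-face protonation in the key step. The last methyl comes from hydrogenation anti to the pyrrolyl group.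

Key step: step 13

Assumption: the chromium–bis(oxazolinyl)carbazole catalyst keeps the sense of induction it shows with simple aldehydes. The ligand enantiomer meant in steps 11 and 15 is the one that turns benzaldehyde into (S)-3-methylidene-5-phenyloxolan-2-one, i.e. allyl transfer to the Si face of RCHO.

Remark: 5-chloropentan-1-ol, nitromethane, butanal, acrolein and ethyl 2-(bromomethyl)acrylate are taken as commercial.

**Route**

Step 1
Reactants: 1 5-chloropentan-1-ol
Product: 2 5-chloropentanal
Conditions: TEMPO (10 mol %), PhI(OAc)2, CH2Cl2, rt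
Reagents that add atoms: none
Why: Nitroxyl-catalysed alcohol oxidation stops at the aldehyde and leaves the primary chloride untouched.

Step 2
Reactants: 2 5-chloropentanal; 3 nitromethane
Product: 5 (E)-6-chloro-1-nitrohex-1-ene, via nitro alcohol 4 (not isolated)
Conditions: MeNO2 (5 equiv), KOt-Bu (10 mol %), THF–t-BuOH, 0 °C; concentrate; then MsCl, Et3N, CH2Cl2, 0 °C
Reagents that add atoms: none
Why: Henry addition followed by mesylation and E1cB elimination should give the conjugated nitroalkene as the more stable E isomer.

Step 3
Reactants: 5 (E)-6-chloro-1-nitrohex-1-ene; 6 butanal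
Product: 8 (2R,3R)-7-chloro-2-ethyl-3-(nitromethyl)heptan-1-ol, via aldehyde 7 (not isolated)
Conditions: (S)-α,α-diphenylprolinol trimethylsilyl ether (10 mol %), 4-nitrophenol (20 mol %), butanal (3 equiv), toluene, 0 °C → rt; then NaBH4, EtOH, 0 °C
Reagents that add atoms: none
Why: In this enamine-catalysed Michael addition the E-enamine, shielded on one face by the diphenyl(silyloxy)methyl group, adds through an acyclic synclinal transition state to give the syn (2R,3R) adduct, and immediate borohydride reduction removes the epimerisable aldehyde.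

Step 4
Reactants: 8 (2R,3R)-7-chloro-2-ethyl-3-(nitromethyl)heptan-1-ol
Product: 9 tert-butyl{[(2R,3R)-7-chloro-2-ethyl-3-(nitromethyl)heptyl]oxy}diphenylsilane
Conditions: t-BuPh2SiCl, imidazole, CH2Cl2, rt
Reagents that add atoms: tert-butyl(chloro)diphenylsilane, CC(C)(C)[Si](Cl)(c1ccccc1)c1ccccc1
Why: Standard silylation of the primary alcohol gives an ether that should tolerate the base and mild acid of steps 5 to 8.

Step 5
Reactants: 9 silyl ether; 10 acrolein
Product: 12 tert-butyl({(2R)-2-[(5R)-9-chloro-1,1-dimethoxy-4-nitrononan-5-yl]butyl}oxy)diphenylsilane, via nitro aldehyde 11 (not isolated)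
Conditions: acrolein (1.2 equiv), DBU (10 mol %), MeCN, −20 → 0 °C; then HC(OMe)3, PPTS (30 mol %), MeOH, rt
Reagents that add atoms: trimethyl orthoformate, COC(OC)OC
Why: The base-catalysed nitro-Michael addition uses the nitro-bearing carbon as an acyl-anion equivalent to add the three remaining pyrrole carbons, the branched neighbour disfavours a second addition, and in-situ acetalisation masks the new aldehyde; the nitro-bearing centre forms as a mixture and is erased in step 6.

Step 6
Reactants: 12 nitro acetal
Product: 14 (5R)-5-[(2R)-1-{[tert-butyl(diphenyl)silyl]oxy}butan-2-yl]-9-chloro-1,1-dimethoxynonan-4-one, via potassium nitronate 13 (not isolated)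
Conditions: KOH, MeOH, 0 °C; then KMnO4, MgSO4, H2O, 0 °C
Reagents that add atoms: potassium permanganate, [K+].[O-][Mn](=O)(=O)=O
Why: In this oxidative Nef reaction permanganate cleaves the C=N bond of the secondary nitronate within minutes at 0 °C, conditions under which acetal, silyl ether and chloride are inert and the adjacent stereocentre should not epimerise.

Step 7
Reactants: 14 chloro keto acetal
Product: 15 (5R)-9-azido-5-[(2R)-1-{[tert-butyl(diphenyl)silyl]oxy}butan-2-yl]-1,1-dimethoxynonan-4-one
Conditions: NaN3, NaI (10 mol %), DMF, 50 °C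
Reagents that add atoms: sodium azide, [Na+].[N-]=[N+]=[N-]
Why: SN2 displacement of the primary chloride by azide under iodide catalysis is too weakly basic to enolise the ketone.

Step 8
Reactants: 15 azido keto acetal
Product: 17 (9R)-9-[(2R)-1-{[tert-butyl(diphenyl)silyl]oxy}butan-2-yl]-6,7,8,9-tetrahydro-5H-pyrrolo[1,2-a]azepine, via amine 16 (not isolated)
Conditions: PPh3, THF–H2O (9:1), 45 °C; then AcOH, 60 °C, 0.01 M
Reagents that add atoms: none
Why: Staudinger reduction frees the amine, aqueous acid unmasks the aldehyde, and a tethered Paal–Knorr condensation (seven-membered hemiaminal with the ketone, then five-membered closure onto the aldehyde and loss of water) builds azepine and pyrrole together, the pathway through hemiaminals and not enamines keeping the stereocentre next to the ketone.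

Step 9
Reactants: 17 silyl-protected pyrroloazepine
Product: 18 (2R)-2-[(9R)-6,7,8,9-tetrahydro-5H-pyrrolo[1,2-a]azepin-9-yl]butan-1-ol
Conditions: Bu4NF, THF, rt
Reagents that add atoms: none
Why: Fluoride cleaves the Si–O bond and nothing else in the molecule reacts with it.

Step 10
Reactants: 18 pyrroloazepine alcohol
Product: 19 (2R)-2-[(9R)-6,7,8,9-tetrahydro-5H-pyrrolo[1,2-a]azepin-9-yl]butanal
Conditions: SO3·pyridine, DMSO, i-Pr2NEt, CH2Cl2, 0 °C
Reagents that add atoms: none
Why: Parikh–Doering oxidation is non-acidic, should give the α-branched aldehyde without epimerisation and should not attack the electron-rich pyrrole.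

Step 11
Reactants: 19 pyrroloazepine aldehyde; 20 ethyl 2-(bromomethyl)acrylate
Product: 22 (5S)-3-methylidene-5-{(1R)-1-[(9R)-6,7,8,9-tetrahydro-5H-pyrrolo[1,2-a]azepin-9-yl]propyl}oxolan-2-one, via silyl ether 21 (not isolated)
Conditions: CrCl2 (10 mol %), chiral 1,8-bis(oxazolinyl)carbazole ligand (12 mol %), Mn powder, Me3SiCl, i-Pr2NEt (30 mol %), THF, rt; then Bu4NF, THF, 0 °C
Reagents that add atoms: none
Why: In this catalytic asymmetric Nozaki–Hiyama–Kishi-type 2-(ethoxycarbonyl)allylation the ligand-bound allylchromium species delivers the allyl group to the Si face of the aldehyde (new O-bearing centre S, against the inherent 1,2-induction of the α-stereocentre, so the catalyst must dominate), and desilylation releases an alkoxide that closes the lactone on the ester.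

Step 12
Reactants: 22 α-methylidene lactone
Product: 23 (5R)-3-methyl-5-{(1R)-1-[(9R)-6,7,8,9-tetrahydro-5H-pyrrolo[1,2-a]azepin-9-yl]propyl}furan-2(5H)-one
Conditions: RhCl3·3H2O (5 mol %), EtOH, 70 °C
Reagents that add atoms: none
Why: In this metal-hydride alkene isomerisation a rhodium hydride adds to the exocyclic alkene and β-hydride elimination toward the ring CH2 gives the more substituted conjugated butenolide; the γ-hydrogen is not involved, so the O-bearing centre keeps its geometry (its descriptor changes from S to R only because the CIP priorities change).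

Step 13
Reactants: 23 butenolide
Product: 24 tetracyclic lactone (core of the target without the pendant lactone)
Conditions: Sc(OTf)3 (20 mol %), MeCN, 0.005 M, 50 °C
Reagents that add atoms: none
Why: Sc(OTf)3 binds the lactone carbonyl, the pyrrole β-carbon next to the azepine-fused α-carbon adds to the butenolide β-carbon, the σ-complex loses its proton to restore the pyrrole, and the scandium enolate is protonated at the α-carbon. The closest known reaction type is the Lewis-acid-catalysed intramolecular Friedel–Crafts conjugate addition of pyrroles and indoles to enones and unsaturated lactones. The one new ring, the cyclohexane, closes 6-exo-trig with respect to the butenolide alkene. At the lactone β-carbon (S) the three-atom tether from the γ-carbon lets the nucleophile reach only the face syn to it, which forces the cis ring fusion. At the α-carbon (S) kinetic protonation on the convex face of the new bicycle should place the methyl group on the concave face. The step needs β- over α-selectivity on the pyrrole: only the β-carbon adjacent to the tethered α-carbon can reach the acceptor, and high dilution suppresses intermolecular attack through the free α-position, while the three existing stereocentres are not touched.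

Step 14
Reactants: 24 tetracyclic lactone
Product: 26 tetracyclic pyrrole aldehyde, via iminium chloride 25 (not isolated)
Conditions: POCl3, DMF, ClCH2CH2Cl, 0 °C → rt; then aq. NaOAc, rt
Reagents that add atoms: N,N-dimethylformamide, CN(C)C=O; water, O
Why: Vilsmeier–Haack formylation attacks the only free pyrrole α-position, which is far more nucleophilic than the remaining β-CH, and buffered hydrolysis spares the lactone and its α-stereocentre.

Step 15
Reactants: 26 tetracyclic pyrrole aldehyde; 20 ethyl 2-(bromomethyl)acrylate
Product: 28 α-methylidene bis-lactone, via silyl ether 27 (not isolated)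
Conditions: CrCl2 (10 mol %), same ligand enantiomer as in step 11 (12 mol %), Mn powder, Me3SiCl, i-Pr2NEt (30 mol %), THF, rt; then Bu4NF, THF, 0 °C
Reagents that add atoms: none
Why: This is the same chromium-catalysed asymmetric allylation with lactonisation as in step 11; the existing stereocentres are remote, so the ligand alone should direct the allyl group to the Si face of the formyl group (new centre S), and fluoride-induced lactonisation avoids acid, under which a pyrrol-2-yl carbinol would ionise.

Step 16
Reactants: 28 α-methylidene bis-lactone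
Product: 29 bisdehydroneotuberostemonine
Conditions: H2 (1 atm), RhCl(PPh3)3 (10 mol %), toluene–EtOH, rt
Reagents that add atoms: none
Why: Homogeneous hydrogenation should reduce only the unhindered exocyclic alkene, delivering hydrogen to the face opposite the pyrrolyl group on the lactone γ-carbon so that the new methyl ends cis to it (S), and the neutral rhodium catalyst avoids hydrogenolysis of the pyrrolylmethyl C–O bond.

**Compound list**

1 | 5-chloropentan-1-ol | OCCCCCCl | starting material
2 | 5-chloropentanal | O=CCCCCCl | intermediate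
3 | nitromethane | C[N+](=O)[O-] | starting material
4 | 6-chloro-1-nitrohexan-2-ol (racemic, not isolated) | OC(CCCCCl)C[N+](=O)[O-] | intermediate
5 | (E)-6-chloro-1-nitrohex-1-ene | ClCCCC/C=C/[N+](=O)[O-] | intermediate
6 | butanal | CCCC=O | starting material
7 | (2R,3R)-7-chloro-2-ethyl-3-(nitromethyl)heptanal (not isolated) | CC[C@H]([C@H](C[N+](=O)[O-])CCCCCl)C=O | intermediate
8 | (2R,3R)-7-chloro-2-ethyl-3-(nitromethyl)heptan-1-ol | CC[C@H]([C@H](C[N+](=O)[O-])CCCCCl)CO | intermediate
9 | tert-butyl{[(2R,3R)-7-chloro-2-ethyl-3-(nitromethyl)heptyl]oxy}diphenylsilane | CC[C@H]([C@H](C[N+](=O)[O-])CCCCCl)CO[Si](c1ccccc1)(c1ccccc1)C(C)(C)C | intermediate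
10 | acrolein (prop-2-enal) | C=CC=O | starting material
11 | (5R)-5-[(2R)-1-{[tert-butyl(diphenyl)silyl]oxy}butan-2-yl]-9-chloro-4-nitrononanal, both C-4 epimers (not isolated) | CC[C@H]([C@H](C(CCC=O)[N+](=O)[O-])CCCCCl)CO[Si](c1ccccc1)(c1ccccc1)C(C)(C)C | intermediate
12 | tert-butyl({(2R)-2-[(5R)-9-chloro-1,1-dimethoxy-4-nitrononan-5-yl]butyl}oxy)diphenylsilane, both C-4 epimers | CC[C@H]([C@H](C(CCC(OC)OC)[N+](=O)[O-])CCCCCl)CO[Si](c1ccccc1)(c1ccccc1)C(C)(C)C | intermediate
13 | potassium nitronate of 12 (not isolated) | CC[C@H]([C@H](C(CCC(OC)OC)=[N+]([O-])[O-])CCCCCl)CO[Si](c1ccccc1)(c1ccccc1)C(C)(C)C.[K+] | intermediate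
14 | (5R)-5-[(2R)-1-{[tert-butyl(diphenyl)silyl]oxy}butan-2-yl]-9-chloro-1,1-dimethoxynonan-4-one | CC[C@H]([C@H](C(=O)CCC(OC)OC)CCCCCl)CO[Si](c1ccccc1)(c1ccccc1)C(C)(C)C | intermediate
15 | (5R)-9-azido-5-[(2R)-1-{[tert-butyl(diphenyl)silyl]oxy}butan-2-yl]-1,1-dimethoxynonan-4-one | CC[C@H]([C@H](C(=O)CCC(OC)OC)CCCCN=[N+]=[N-])CO[Si](c1ccccc1)(c1ccccc1)C(C)(C)C | intermediate
16 | (5R)-9-amino-5-[(2R)-1-{[tert-butyl(diphenyl)silyl]oxy}butan-2-yl]-1,1-dimethoxynonan-4-one (not isolated) | CC[C@H]([C@H](C(=O)CCC(OC)OC)CCCCN)CO[Si](c1ccccc1)(c1ccccc1)C(C)(C)C | intermediate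
17 | (9R)-9-[(2R)-1-{[tert-butyl(diphenyl)silyl]oxy}butan-2-yl]-6,7,8,9-tetrahydro-5H-pyrrolo[1,2-a]azepine | CC[C@H]([C@H]1CCCCn2cccc12)CO[Si](c1ccccc1)(c1ccccc1)C(C)(C)C | intermediate
18 | (2R)-2-[(9R)-6,7,8,9-tetrahydro-5H-pyrrolo[1,2-a]azepin-9-yl]butan-1-ol | CC[C@H]([C@H]1CCCCn2cccc12)CO | intermediate
19 | (2R)-2-[(9R)-6,7,8,9-tetrahydro-5H-pyrrolo[1,2-a]azepin-9-yl]butanal | CC[C@H]([C@H]1CCCCn2cccc12)C=O | intermediate
20 | ethyl 2-(bromomethyl)acrylate | C=C(CBr)C(=O)OCC | starting material
21 | ethyl (4S,5R)-2-methylidene-5-[(9R)-6,7,8,9-tetrahydro-5H-pyrrolo[1,2-a]azepin-9-yl]-4-[(trimethylsilyl)oxy]heptanoate (not isolated) | CC[C@H]([C@H]1CCCCn2cccc12)[C@@H](O[Si](C)(C)C)CC(=C)C(=O)OCC | intermediate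
22 | (5S)-3-methylidene-5-{(1R)-1-[(9R)-6,7,8,9-tetrahydro-5H-pyrrolo[1,2-a]azepin-9-yl]propyl}oxolan-2-one | CC[C@H]([C@H]1CCCCn2cccc12)[C@H]1OC(=O)C(=C)C1 | intermediate
23 | (5R)-3-methyl-5-{(1R)-1-[(9R)-6,7,8,9-tetrahydro-5H-pyrrolo[1,2-a]azepin-9-yl]propyl}furan-2(5H)-one | CC[C@H]([C@H]1CCCCn2cccc12)[C@H]1OC(=O)C(C)=C1 | intermediate
24 | tetracyclic lactone: pyrrole β-carbon of 23 bonded to the former butenolide β-carbon, cis-fused α-methyl-γ-lactone on the new cyclohexane; centres R (CH–Et), R (CH–O), S (CH–CH3), S (lactone β-CH), R (azepine CH) | CC[C@H]1[C@H]2OC(=O)[C@@H](C)[C@H]2c2ccn3c2[C@@H]1CCCC3 | intermediate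
25 | N,N-dimethyliminium chloride of 26 (not isolated) | CC[C@H]1[C@H]2OC(=O)[C@@H](C)[C@H]2c2cc(C=[N+](C)C)n3c2[C@@H]1CCCC3.[Cl-] | intermediate
26 | 24 carrying a formyl group on the free pyrrole α-carbon | CC[C@H]1[C@H]2OC(=O)[C@@H](C)[C@H]2c2cc(C=O)n3c2[C@@H]1CCCC3 | intermediate
27 | ethyl (4S)-2-methylidene-4-[(trimethylsilyl)oxy]butanoate bonded through C-4 to the pyrrole α-carbon of 24 (not isolated) | CC[C@H]1[C@H]2OC(=O)[C@@H](C)[C@H]2c2cc([C@@H](O[Si](C)(C)C)CC(=C)C(=O)OCC)n3c2[C@@H]1CCCC3 | intermediate
28 | 24 carrying a (2S)-4-methylidene-5-oxooxolan-2-yl group on the pyrrole α-carbon | CC[C@H]1[C@H]2OC(=O)[C@@H](C)[C@H]2c2cc([C@@H]3CC(=C)C(=O)O3)n3c2[C@@H]1CCCC3 | intermediate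
29 | bisdehydroneotuberostemonine: 24 carrying a (2S,4S)-4-methyl-5-oxooxolan-2-yl group on the pyrrole α-carbon | CC[C@H]1[C@H]2OC(=O)[C@@H](C)[C@H]2c2cc([C@@H]3C[C@H](C)C(=O)O3)n3c2[C@@H]1CCCC3 | target

**Step count and risks**

Total step count: 16. Longest linear sequence: 16 steps, from 1 to 29.

Steps most likely to fail:

Step 13. The α-methylbutenolide may be too poor an acceptor for the moderately nucleophilic pyrrole β-carbon. Intermolecular attack through the free α-position or simple non-reaction could then win, and the enol may be protonated on both faces. Fallback: from 23 the same bond is closed with palladium (Pd(OAc)2, divalent palladium, with tert-butyl perbenzoate in AcOH–dioxane at 70 °C). C–H palladation at the pyrrole β-carbon, syn carbopalladation of the butenolide alkene on the tether face and β-hydride elimination toward the methyl group should give the cis-fused α-methylidene tetracyclic lactone F1. Hydrogenation (H2, RhCl(PPh3)3, toluene) from the convex face then places the methyl group on the concave face and returns to 24.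

Step 11. The catalyst has to overrule the inherent 1,2-induction of the α-branched aldehyde (mismatched pairing). Facial selectivity may therefore erode, and a slow reaction gives the aldehyde time to epimerise. Fallback: from 19 the allylation is run with the enantiomeric ligand (matched pairing, Re face) and without fluoride, to give the (4R)-configured silyl ether F2. LiOH in aqueous THF removes the ethyl ester and the silyl group to give the (4R)-hydroxy acid F3. Mitsunobu lactonisation (PPh3, DIAD, THF, 0 °C) closes the lactone with inversion at the carbinol carbon and returns to 22.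

Step 8. Seven-membered ring closure in the condensation may lose to intermolecular imine formation and oligomerisation. Prolonged contact of the ketone with amine and acid may also epimerise the neighbouring stereocentre through enamine tautomers. Fallback: from 14 (step 7 is skipped) a Paal–Knorr condensation with NH4OAc in AcOH at 50 °C gives the N-unsubstituted pyrrole F4. NaH in DMF (0 °C → rt, 0.01 M) then closes the azepine by intramolecular N-alkylation with the primary chloride and returns to 17.

**Further compounds**

F1 | step 13 | cis-fused α-methylidene tetracyclic lactone (24 with C=CH2 in place of CH–CH3) | CC[C@H]1[C@H]2OC(=O)C(=C)[C@H]2c2ccn3c2[C@@H]1CCCC3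
F2 | step 11 | ethyl (4R,5R)-2-methylidene-5-[(9R)-6,7,8,9-tetrahydro-5H-pyrrolo[1,2-a]azepin-9-yl]-4-[(trimethylsilyl)oxy]heptanoate | CC[C@H]([C@H]1CCCCn2cccc12)[C@H](O[Si](C)(C)C)CC(=C)C(=O)OCC
F3 | step 11 | (4R,5R)-4-hydroxy-2-methylidene-5-[(9R)-6,7,8,9-tetrahydro-5H-pyrrolo[1,2-a]azepin-9-yl]heptanoic acid | CC[C@H]([C@H]1CCCCn2cccc12)[C@H](O)CC(=C)C(=O)O
F4 | step 8 | tert-butyl{[(2R,3R)-7-chloro-2-ethyl-3-(1H-pyrrol-2-yl)heptyl]oxy}diphenylsilane | CC[C@H]([C@H](c1ccc[nH]1)CCCCCl)CO[Si](c1ccccc1)(c1ccccc1)C(C)(C)C
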